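The oxolane ring (O1; C2 with the aryl group; C3 with CH2OH; C4 with the aroyl group; C5 a methylene) is cut at O1–C2 and C4–C5. This leaves the chain C2–C3–C4, benzylic at one end and acyl-substituted at the other, which is a ring-opened cyclopropane bearing a donor at C2 and acceptors at C4, plus O1=C5H2, which is formaldehyde. One Lewis acid (3+2) annulation should form both bonds and the ring and fix C2 by inversion. Its precursor is an enantiopure trans 2-aryl-3-(silyloxymethyl)cyclopropane-1,1-diester from an aminocatalytic cyclopropanation; afterwards one ester is excised and the other becomes the aryl ketone, trans to C3.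

Key step: step 4

Remark on the chemistry: formaldehyde is treated as the commercial starting material; it is bought as paraformaldehyde and cracked to the anhydrous monomer just before use.
Remark on locants: the overview counts the ring as O1, C2 (aryl) to C5 (methylene). The compound names use systematic locants, in which the aryl-bearing carbon is C5, the CH2O-bearing carbon is C4 and the acyl-bearing carbon is C3.

Step 1
Reactants: 1 (E)-3,4,5-trimethoxycinnamaldehyde; 2 dimethyl bromomalonate
Product: 3 dimethyl (2R,3S)-2-formyl-3-(3,4,5-trimethoxyphenyl)cyclopropane-1,1-dicarboxylate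
Conditions: (S)-2-[diphenyl(trimethylsilyloxy)methyl]pyrrolidine (20 mol%), 2,6-lutidine (1.1 equiv), CH2Cl2, 0 °C → rt
Reagents that add atoms: none
Why: Iminium–enamine Michael-initiated ring closure: the (S)-amine forms an E-iminium ion whose Re face at the β-carbon is screened by the diphenyl(silyloxy)methyl group, so the bromomalonate carbanion adds to the Si face and sets the aryl-bearing centre as S, and the resulting enamine displaces bromide in a 3-exo-tet alkylation that places the formyl group trans to the aryl group.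

Step 2
Reactants: 3 dimethyl (2R,3S)-2-formyl-3-(3,4,5-trimethoxyphenyl)cyclopropane-1,1-dicarboxylate
Product: 4 dimethyl (2R,3S)-2-(hydroxymethyl)-3-(3,4,5-trimethoxyphenyl)cyclopropane-1,1-dicarboxylate
Conditions: NaBH4 (0.5 equiv), MeOH/CH2Cl2, −40 °C; pH 7 phosphate buffer; crude used at once
Reagents that add atoms: none
Why: Chemoselective borohydride reduction of the aldehyde beside the methyl esters touches no stereocentre, and the low temperature and neutral quench are chosen to keep the new hydroxymethyl group from closing onto the cis ester.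

Step 3
Reactants: 4 dimethyl (2R,3S)-2-(hydroxymethyl)-3-(3,4,5-trimethoxyphenyl)cyclopropane-1,1-dicarboxylate
Product: 5 dimethyl (2R,3S)-2-{[(triisopropylsilyl)oxy]methyl}-3-(3,4,5-trimethoxyphenyl)cyclopropane-1,1-dicarboxylate
Conditions: TIPSOTf (1.2 equiv), 2,6-lutidine (2 equiv), CH2Cl2, −78 °C
Reagents that add atoms: triisopropylsilyl trifluoromethanesulfonate, CC(C)[Si](C(C)C)(C(C)C)OS(=O)(=O)C(F)(F)F
Why: Silyl ether formation with a silyl triflate and a hindered pyridine base is fast at −78 °C, so the alcohol is capped before it can lactonise, and the bulky, weakly Lewis-basic triisopropylsilyl ether should neither bind the tin catalyst of step 4 nor be lost in the hot dealkoxycarbonylation of step 5.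

Step 4
Reactants: 5 dimethyl (2R,3S)-2-{[(triisopropylsilyl)oxy]methyl}-3-(3,4,5-trimethoxyphenyl)cyclopropane-1,1-dicarboxylate; 6 formaldehyde
Product: 7 dimethyl (4R,5R)-4-{[(triisopropylsilyl)oxy]methyl}-5-(3,4,5-trimethoxyphenyl)dihydrofuran-3,3(2H)-dicarboxylate
Conditions: CH2O (monomer, ca. 5 equiv, CH2Cl2 solution), Sn(OTf)2 (10 mol%), 4 Å MS, CH2Cl2, −40 °C → rt
Reagents that add atoms: none
Why: Sn(OTf)2 chelates the geminal diester and weakens the bond between the malonate carbon and the aryl-bearing carbon; the formaldehyde oxygen then displaces the malonate carbon from the rear of that benzylic carbon (SN2-like), giving a tin malonate enolate tethered to an oxocarbenium ion, and the enolate carbon adds to the CH2=O+ carbon. The closest known reaction is the Lewis acid catalysed (3+2) annulation of 2-arylcyclopropane-1,1-diesters with aldehydes, which is stereospecific with inversion at the donor carbon. The oxolane ring closes by an aldol-type 5-(enolexo)-endo-trig attack, endo because the C=O+ bond ends up inside the new ring, a mode that is routine for oxocarbenium electrophiles. The one stereocentre that changes, C5 of 7, is controlled by the benzylic centre of 5 through backside attack, so the trans cyclopropane should give the 4,5-cis ring (2,3-cis in the locants of the overview), while C4 of 7 is carried through untouched and the formaldehyde carbon is not stereogenic. The step needs cleavage of the aryl-bearing bond and not the silyloxymethyl-bearing one, which the cation-stabilising trimethoxyphenyl group secures, and it needs capture to outrun ionisation to a free benzylic cation, which the low temperature, the excess of the small aldehyde and a mild catalyst of divalent tin are meant to secure.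

Step 5
Reactants: 7 dimethyl (4R,5R)-4-{[(triisopropylsilyl)oxy]methyl}-5-(3,4,5-trimethoxyphenyl)dihydrofuran-3,3(2H)-dicarboxylate
Product: 9 methyl (3S,4R,5R)-4-{[(triisopropylsilyl)oxy]methyl}-5-(3,4,5-trimethoxyphenyl)tetrahydrofuran-3-carboxylate, via monoester C3-epimer mixture 8 (not isolated)
Conditions: LiCl (3 equiv), H2O (2 equiv), DMSO, 150 °C; then NaOMe (0.2 equiv), MeOH, rt
Reagents that add atoms: none
Why: Krapcho dealkoxycarbonylation (chloride demethylates one ester, the carboxylate loses CO2 and water protonates the ester enolate) followed by methoxide equilibration, which should set C3 under thermodynamic control with the ester trans to the neighbouring silyloxymethyl group and to the aryl group.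

Step 6
Reactants: 9 methyl (3S,4R,5R)-4-{[(triisopropylsilyl)oxy]methyl}-5-(3,4,5-trimethoxyphenyl)tetrahydrofuran-3-carboxylate
Product: 10 (3S,4R,5R)-N-methoxy-N-methyl-4-{[(triisopropylsilyl)oxy]methyl}-5-(3,4,5-trimethoxyphenyl)tetrahydrofuran-3-carboxamide
Conditions: MeNH(OMe)·HCl (2 equiv), iPrMgCl (4 equiv), THF, −20 → 0 °C
Reagents that add atoms: N,O-dimethylhydroxylamine hydrochloride, CNOC.Cl
Why: Ester aminolysis by chloromagnesium N-methoxy-N-methylamide made in the flask is the first half of a Weinreb ketone synthesis, and since C3 already holds its favoured trans arrangement, reversible enolisation by the magnesium base cannot change it.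

Step 7
Reactants: 10 (3S,4R,5R)-N-methoxy-N-methyl-4-{[(triisopropylsilyl)oxy]methyl}-5-(3,4,5-trimethoxyphenyl)tetrahydrofuran-3-carboxamide; 11 5-bromo-1,2,3-trimethoxybenzene
Product: 13 [(3S,4R,5R)-4-{[(triisopropylsilyl)oxy]methyl}-5-(3,4,5-trimethoxyphenyl)tetrahydrofuran-3-yl](3,4,5-trimethoxyphenyl)methanone, via 3,4,5-trimethoxyphenylmagnesium bromide 12 (not isolated)
Conditions: 11, Mg, THF, 40 °C; then 10, THF, 0 °C → rt; aq. NH4Cl
Reagents that add atoms: none
Why: Grignard formation from 11 and addition to the N-methoxy-N-methylamide (Weinreb ketone synthesis) should deliver one aryl group only, because the five-membered magnesium chelate of the tetrahedral adduct persists until the quench and the ketone is released on work-up with C3 intact.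

Step 8
Reactants: 13 [(3S,4R,5R)-4-{[(triisopropylsilyl)oxy]methyl}-5-(3,4,5-trimethoxyphenyl)tetrahydrofuran-3-yl](3,4,5-trimethoxyphenyl)methanone
Product: 14 [(3S,4R,5R)-4-(hydroxymethyl)-5-(3,4,5-trimethoxyphenyl)tetrahydrofuran-3-yl](3,4,5-trimethoxyphenyl)methanone
Conditions: HF·pyridine, pyridine, THF, 0 °C → rt
Reagents that add atoms: none
Why: Fluoride-driven desilylation of the primary silyl ether under pyridine-buffered, non-basic conditions should leave the epimerisable centre next to the ketone and the benzylic ether of the ring unchanged.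

Compound list
1 | (E)-3,4,5-trimethoxycinnamaldehyde | COc1cc(/C=C/C=O)cc(OC)c1OC | starting material
2 | dimethyl bromomalonate | COC(=O)C(Br)C(=O)OC | starting material
3 | dimethyl (2R,3S)-2-formyl-3-(3,4,5-trimethoxyphenyl)cyclopropane-1,1-dicarboxylate (formyl trans to aryl) | COC(=O)C1(C(=O)OC)[C@H](c2cc(OC)c(OC)c(OC)c2)[C@H]1C=O | intermediate
4 | dimethyl (2R,3S)-2-(hydroxymethyl)-3-(3,4,5-trimethoxyphenyl)cyclopropane-1,1-dicarboxylate | COC(=O)C1(C(=O)OC)[C@H](c2cc(OC)c(OC)c(OC)c2)[C@H]1CO | intermediate
5 | dimethyl (2R,3S)-2-{[(triisopropylsilyl)oxy]methyl}-3-(3,4,5-trimethoxyphenyl)cyclopropane-1,1-dicarboxylate (trans) | COC(=O)C1(C(=O)OC)[C@H](c2cc(OC)c(OC)c(OC)c2)[C@H]1CO[Si](C(C)C)(C(C)C)C(C)C | intermediate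
6 | formaldehyde | C=O | starting material
7 | dimethyl (4R,5R)-4-{[(triisopropylsilyl)oxy]methyl}-5-(3,4,5-trimethoxyphenyl)dihydrofuran-3,3(2H)-dicarboxylate (4,5-cis) | COC(=O)C1(C(=O)OC)CO[C@@H](c2cc(OC)c(OC)c(OC)c2)[C@H]1CO[Si](C(C)C)(C(C)C)C(C)C | intermediate
8 | methyl (4R,5R)-4-{[(triisopropylsilyl)oxy]methyl}-5-(3,4,5-trimethoxyphenyl)tetrahydrofuran-3-carboxylate, mixture of C3 epimers | COC(=O)C1CO[C@@H](c2cc(OC)c(OC)c(OC)c2)[C@H]1CO[Si](C(C)C)(C(C)C)C(C)C | intermediate
9 | methyl (3S,4R,5R)-4-{[(triisopropylsilyl)oxy]methyl}-5-(3,4,5-trimethoxyphenyl)tetrahydrofuran-3-carboxylate (3,4-trans, 4,5-cis) | COC(=O)[C@@H]1CO[C@@H](c2cc(OC)c(OC)c(OC)c2)[C@H]1CO[Si](C(C)C)(C(C)C)C(C)C | intermediate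
10 | (3S,4R,5R)-N-methoxy-N-methyl-4-{[(triisopropylsilyl)oxy]methyl}-5-(3,4,5-trimethoxyphenyl)tetrahydrofuran-3-carboxamide | CON(C)C(=O)[C@@H]1CO[C@@H](c2cc(OC)c(OC)c(OC)c2)[C@H]1CO[Si](C(C)C)(C(C)C)C(C)C | intermediate
11 | 5-bromo-1,2,3-trimethoxybenzene | COc1cc(Br)cc(OC)c1OC | starting material
12 | 3,4,5-trimethoxyphenylmagnesium bromide | COc1cc([Mg]Br)cc(OC)c1OC | intermediate
13 | [(3S,4R,5R)-4-{[(triisopropylsilyl)oxy]methyl}-5-(3,4,5-trimethoxyphenyl)tetrahydrofuran-3-yl](3,4,5-trimethoxyphenyl)methanone | COc1cc(C(=O)[C@@H]2CO[C@@H](c3cc(OC)c(OC)c(OC)c3)[C@H]2CO[Si](C(C)C)(C(C)C)C(C)C)cc(OC)c1OC | intermediate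
14 | [(3S,4R,5R)-4-(hydroxymethyl)-5-(3,4,5-trimethoxyphenyl)tetrahydrofuran-3-yl](3,4,5-trimethoxyphenyl)methanone | COc1cc(C(=O)[C@@H]2CO[C@@H](c3cc(OC)c(OC)c(OC)c3)[C@H]2CO)cc(OC)c1OC | target

Total step count: 8. Longest linear sequence: 8 steps (1 to 14); the aryl Grignard reagent from 11 is made inside step 7.

Steps most likely to fail

1. Step 4. The tin-activated cyclopropane may ionise to a free benzylic cation before the weakly nucleophilic formaldehyde captures it, which would erode the inversion at the aryl-bearing carbon. Formaldehyde may also oligomerise under the Lewis acid, or hydroxymethylate the electron-rich arene. Fallback: setting out from 5, the same annulation would be run with (E)-cinnamaldehyde, a far more nucleophilic partner for which stereospecific inversion is established (Sn(OTf)2, CH2Cl2, rt). This should give dimethyl (2R,4R,5R)-2-[(E)-2-phenylethenyl]-4-{[(triisopropylsilyl)oxy]methyl}-5-(3,4,5-trimethoxyphenyl)dihydrofuran-3,3(2H)-dicarboxylate F1. Oxidative cleavage of the styryl group (OsO4 cat., NaIO4, 2,6-lutidine, dioxane/H2O) would give dimethyl (2S,4R,5R)-2-formyl-4-{[(triisopropylsilyl)oxy]methyl}-5-(3,4,5-trimethoxyphenyl)dihydrofuran-3,3(2H)-dicarboxylate F2. Tsuji–Wilkinson decarbonylation (RhCl(PPh3)3, 1 equiv, toluene, 110 °C) would then excise the formyl carbon and come back to the route at 7. The alkylrhodium intermediate has no β-hydrogen on its quaternary neighbour, so elimination cannot compete.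

2. Step 2. The new hydroxymethyl group may undergo intramolecular transesterification onto the cis ester (lactonisation) during reduction, work-up or before silylation is complete. Fallback: setting out from 1, the silyl ether would be installed before the malonate carbon. Luche reduction (NaBH4, CeCl3·7H2O, MeOH, 0 °C) would give (E)-3-(3,4,5-trimethoxyphenyl)prop-2-en-1-ol F3. Silylation (TIPSCl, imidazole, DMF, rt) would give (E)-triisopropyl{[3-(3,4,5-trimethoxyphenyl)prop-2-en-1-yl]oxy}silane F4. Carbene transfer from dimethyl diazomalonate (Rh2(esp)2 cat., esp = α,α,α′,α′-tetramethyl-1,3-benzenedipropanoate, CH2Cl2, rt) retains the alkene geometry and should give racemic trans dimethyl 2-{[(triisopropylsilyl)oxy]methyl}-3-(3,4,5-trimethoxyphenyl)cyclopropane-1,1-dicarboxylate F5. Preparative HPLC on a chiral stationary phase would then come back to the route at 5.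

3. Step 5. At 150 °C the silyl ether may be lost, the ring may open across its CH2–O bond from the ester enolate, or dealkoxycarbonylation of the hindered quaternary diester may stall. Fallback: setting out from 7, one ester would be hydrolysed (KOH, 1 equiv, MeOH/THF/H2O, 0 °C → rt). The ester trans to the silyloxymethyl group is the more exposed one, and either choice leads on to the same product. This should give (3R,4R,5R)-3-(methoxycarbonyl)-4-{[(triisopropylsilyl)oxy]methyl}-5-(3,4,5-trimethoxyphenyl)tetrahydrofuran-3-carboxylic acid F6. This malonic half-acid would lose CO2 under mild conditions (Cu2O cat., MeCN, 80 °C) and come back to the route at 8, which the methoxide equilibration of step 5 turns into 9.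

Further compounds
F1 | step 4 | dimethyl (2R,4R,5R)-2-[(E)-2-phenylethenyl]-4-{[(triisopropylsilyl)oxy]methyl}-5-(3,4,5-trimethoxyphenyl)dihydrofuran-3,3(2H)-dicarboxylate | COC(=O)C2(C(=O)OC)[C@@H](/C=C/c1ccccc1)O[C@@H](c3cc(OC)c(OC)c(OC)c3)[C@H]2CO[Si](C(C)C)(C(C)C)C(C)C
F2 | step 4 | dimethyl (2S,4R,5R)-2-formyl-4-{[(triisopropylsilyl)oxy]methyl}-5-(3,4,5-trimethoxyphenyl)dihydrofuran-3,3(2H)-dicarboxylate | COC(=O)C1(C(=O)OC)[C@@H](C=O)O[C@@H](c2cc(OC)c(OC)c(OC)c2)[C@H]1CO[Si](C(C)C)(C(C)C)C(C)C
F3 | step 2 | (E)-3-(3,4,5-trimethoxyphenyl)prop-2-en-1-ol | COc1cc(/C=C/CO)cc(OC)c1OC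
F4 | step 2 | (E)-triisopropyl{[3-(3,4,5-trimethoxyphenyl)prop-2-en-1-yl]oxy}silane | COc1cc(/C=C/CO[Si](C(C)C)(C(C)C)C(C)C)cc(OC)c1OC
F5 | step 2 | racemic trans dimethyl 2-{[(triisopropylsilyl)oxy]methyl}-3-(3,4,5-trimethoxyphenyl)cyclopropane-1,1-dicarboxylate | COC(=O)C1(C(=O)OC)[C@H](c2cc(OC)c(OC)c(OC)c2)[C@H]1CO[Si](C(C)C)(C(C)C)C(C)C.COC(=O)C1(C(=O)OC)[C@@H](c2cc(OC)c(OC)c(OC)c2)[C@@H]1CO[Si](C(C)C)(C(C)C)C(C)C
F6 | step 5 | (3R,4R,5R)-3-(methoxycarbonyl)-4-{[(triisopropylsilyl)oxy]methyl}-5-(3,4,5-trimethoxyphenyl)tetrahydrofuran-3-carboxylic acid | COC(=O)[C@@]1(C(=O)O)CO[C@@H](c2cc(OC)c(OC)c(OC)c2)[C@H]1CO[Si](C(C)C)(C(C)C)C(C)C
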